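**Target:** CNP0323842.1, (2R,3R,4S,7R,12S,14S,16S)-2-hydroxytrinervita-1(15),8(19),9E-triene-3,14-diyl diacetate

## Retrosynthetic overview

1. Rings (trinervitane numbering): A is the cyclopentane C4–C5–C6–C7–C16. B is the cyclohexene C1–C2–C3–C4–C16–C15. C is the eleven-membered ring C1, C15, C16, C7–C14.
2. Enabling feature: on ring B the C16–C7 bond and the C2–O bond stand cis-1,4 (both β) on either side of C1=C15, and C7 bears the C8=C19 methylene. This is the retron of a syn 1,4-carbo-oxygenation of the diene C16=C15–C1=C2 by an allylsilane C7=C8–C19–Si held 1,5 to C16 through C4–C5–C6.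
3. Key disconnection: C7–C16 and C2–O together, transannular across the bridged fourteen-membered ring of 26. This is an oxidative union of two π-nucleophiles by divalent palladium.
4. Further disconnections: C1–C14 (Nozaki–Hiyama–Kishi macrocyclization), then C8–C9 and C8–C19 (two couplings on a 1,1-dibromoalkene). C3/C4 come from (S)-carvone and C12 from methyl (R)-3-methylglutarate.
5. Ring order: B (from carvone), then the fourteen-membered ring, then A, whose closure also carves out C.

Key step: step 23

Remark on descriptors: β is the face of ring B that carries C5; C17, C18, C19 and C20 are the carbons on C15, C4, C8 and C12.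

Assumption: the oxazoline–sulfonamide ligand of step 21 is taken to be the enantiomer that favours the 14S carbinol.

## Route

### Fragment 1: ring B (steps 1–10)

Step 1
Reactants: 1 (S)-(+)-carvone
Product: 2 (5S,6R)-2,6-dimethyl-5-(prop-1-en-2-yl)cyclohex-2-en-1-one (trans isomer drawn; its C6 epimer serves equally)
Conditions: LiN(i-Pr)2 (LDA), THF, −78 °C; MeI, −78 → 0 °C
Reagents that add atoms: iodomethane CI
Why: Kinetic α′-deprotonation of the cross-conjugated enone and SN2 methylation (enolate alkylation); the new centre need not be controlled because it is re-enolized in step 2.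

Step 2
Reactants: 2 6-methylcarvone
Product: 3 (5R,6R)-6-allyl-2,6-dimethyl-5-(prop-1-en-2-yl)cyclohex-2-en-1-one (allyl trans to isopropenyl)
Conditions: LiN(i-Pr)2 (LDA), THF, −78 → −20 °C; allyl bromide, DMPU, −78 °C → rt
Reagents that add atoms: allyl bromide C=CCBr
Why: Enolate alkylation of the trisubstituted α′-enolate, in which the halide should approach anti to the neighbouring isopropenyl group and so set quaternary C4 with C5 β and C18 α.

Step 3
Reactants: 3 allyl enone
Product: 4 3-[(1R,6R)-1,3-dimethyl-2-oxo-6-(prop-1-en-2-yl)cyclohex-3-en-1-yl]propanal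
Conditions: PdCl2(PhCN)2 (10 mol %), CuCl2·2H2O (10 mol %), AgNO2 (5 mol %), O2 (1 atm), t-BuOH/MeNO2 15:1, rt
Reagents that add atoms: dioxygen O=O
Why: Nitrite-modified aldehyde-selective Wacker-type oxidation, a reaction type established for allyl groups on quaternary carbons; the 1,1-disubstituted and the conjugated alkene should stay untouched.

Step 4
Reactants: 4 aldehyde
Product: 5 (5R,6R)-6-(4,4-dibromobut-3-en-1-yl)-2,6-dimethyl-5-(prop-1-en-2-yl)cyclohex-2-en-1-one
Conditions: CBr4, PPh3, CH2Cl2, 0 °C
Reagents that add atoms: tetrabromomethane BrC(Br)(Br)Br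
Why: Dibromomethylenation (first stage of the Corey–Fuchs sequence), which takes the aldehyde only because the ketone is conjugated and neopentylic.

Step 5
Reactants: 5 dibromoalkene enone
Product: 6 1β,15β-epoxy ketone (C16 ketone, C3 α-isopropenyl)
Conditions: H2O2 (30 %), NaOH (cat.), MeOH, 0 °C
Reagents that add atoms: hydrogen peroxide OO
Why: Weitz–Scheffer nucleophilic epoxidation picks the only electron-poor conjugated alkene; attack anti to the isopropenyl group is expected, and both new centres are erased in steps 7 and 9.

Step 6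
Reactants: 6 epoxy ketone
Product: 8 epoxy ketone 3α-acetate, via methoxy hydroperoxide 7 (not isolated)
Conditions: O3, CH2Cl2/MeOH 4:1, −78 °C, N2 purge; then Ac2O, Et3N, DMAP (cat.), CH2Cl2, 0 → 40 °C
Reagents that add atoms: ozone [O-][O+]=O; methanol CO (its atoms stay only in 7)
Why: Ozonolysis in methanol followed by Criegee rearrangement of the derived peracetate, in which C3 migrates to oxygen with retention so that the isopropenyl group becomes the C3 α-acetate; the dibromoalkene is too electron-poor for ozone.

Step 7
Reactants: 8 epoxy ketone acetate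
Product: 9 (3S,4S)-allylic alcohol: C15=C16, C1 β-OH, C3 α-OAc
Conditions: N2H4·H2O, AcOH, MeOH, 0 °C → rt
Reagents that add atoms: none
Why: Wharton transposition, in which the epoxy hydrazone collapses with loss of N2 and so moves oxygen from C16 to C1 and the alkene to C15=C16; the C1 configuration follows from the epoxide and is erased in step 9.

Step 8
Reactants: 9 allylic alcohol acetate
Product: 10 (3S,4S)-1β,3α-diol
Conditions: K2CO3, MeOH, rt
Reagents that add atoms: none
Why: Base-catalysed transesterification, placed at the one stage that holds no ketone so that neither retro-aldol cleavage nor β-elimination at C3 is possible.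

Step 9
Reactants: 10 diol
Product: 11 (3S,4S)-3α-hydroxy enone (C1 ketone, C15=C16)
Conditions: MnO2, CH2Cl2, rt
Reagents that add atoms: none
Why: MnO2 oxidizes only the allylic C1 carbinol under neutral conditions, which completes the 1,3-carbonyl transposition and leaves the C3 carbinol alone.

Step 10
Reactants: 11 hydroxy enone
Product: 12 3α-triethylsilyloxy enone (fragment 1)
Conditions: Et3SiOTf, 2,6-lutidine, CH2Cl2, −78 °C
Reagents that add atoms: triethylsilyl triflate CC[Si](CC)(CC)OS(=O)(=O)C(F)(F)F
Why: Silylation of the hindered carbinol with a silyl triflate and a weak hindered base, which turns the C3 oxygen into a poor leaving group for the enolization in step 18.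

### Fragment 2: C9–C14 (steps 11–15)

Step 11
Reactants: 13 methyl (R)-3-methylglutarate
Product: 15 (R)-4-methyloxan-2-one, via hydroxy ester 14 (not isolated)
Conditions: BH3·SMe2, THF, 0 °C → rt; then TsOH (cat.), CH2Cl2, rt
Reagents that add atoms: none
Why: Chemoselective borane reduction of the acid beside the ester, followed by lactonization; C12 comes unchanged from the chiral pool.

Step 12
Reactants: 15 lactone
Product: 16 (4R)-4-methyloxan-2-ol (anomers)
Conditions: i-Bu2AlH, CH2Cl2, −78 °C
Reagents that add atoms: none
Why: Partial reduction of a lactone, which stops at the tetrahedral aluminium alkoxide at low temperature and gives the lactol on work-up.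

Step 13
Reactants: 16 lactol
Product: 17 (S)-3-methylhex-5-yn-1-ol
Conditions: dimethyl (1-diazo-2-oxopropyl)phosphonate, K2CO3, MeOH, 0 °C → rt
Reagents that add atoms: dimethyl (1-diazo-2-oxopropyl)phosphonate CC(=O)C(=[N+]=[N-])P(=O)(OC)OC
Why: Seyferth–Gilbert homologation of the open hydroxy aldehyde form of the lactol, which adds C9 and frees the C14 hydroxyl.

Step 14
Reactants: 17 alkynol
Product: 18 (S)-triethyl[(3-methylhex-5-yn-1-yl)oxy]silane
Conditions: Et3SiCl, imidazole, CH2Cl2, 0 °C
Reagents that add atoms: chlorotriethylsilane CC[Si](Cl)(CC)CC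
Why: Standard silylation of a primary alcohol; the same group as on C3 allows one joint removal in step 19.

Step 15
Reactants: 18 silyl alkyne
Product: 19 (S,E)-alkenyl pinacol boronate (fragment 2)
Conditions: pinacolborane, Cp2ZrHCl (10 mol %), Et3N (10 mol %), neat, 60 °C
Reagents that add atoms: pinacolborane [H]B1OC(C)(C)C(C)(C)O1
Why: Zirconocene-catalysed syn hydroboration of a terminal alkyne, which places boron on C9 and sets the E geometry of C9=C10.

### Union, macrocycle and end game (steps 16–24)

Step 16
Reactants: 12 fragment 1; 19 fragment 2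
Product: 20 (7Z,9E)-8-bromo diene (C6 and C9 trans across C7=C8)
Conditions: Pd(PPh3)4 (5 mol %), TlOEt, THF/H2O 4:1, rt
Reagents that add atoms: none
Why: Suzuki–Miyaura coupling of a 1,1-dibromoalkene, in which oxidative addition should take the less hindered C–Br bond trans to the alkyl chain and so fix C9 trans to C6.

Step 17
Reactants: 20 bromo diene
Product: 21 2-(trimethylsilylmethyl) diene ketone (C19 cis to C6)
Conditions: Me3SiCH2MgCl, ZnCl2, THF, 0 °C; then 20, Pd(P(t-Bu)3)2 (5 mol %), rt
Reagents that add atoms: (trimethylsilylmethyl)zinc chloride C[Si](C)(C)C[Zn]Cl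
Why: Negishi coupling, which with the bulky trialkylphosphine catalyst should proceed with retention at 2-bromo-1,3-dienes; the organozinc tolerates the enone and the silyl ethers.

Step 18
Reactants: 21 ketone
Product: 22 ring B dienyl triflate (C16=C15–C1(OTf)=C2)
Conditions: KN(SiMe3)2, THF, −78 °C; N-(5-chloro-2-pyridyl)bis(trifluoromethanesulfonimide), −78 °C
Reagents that add atoms: N-(5-chloro-2-pyridyl)bis(trifluoromethanesulfonimide) O=S(=O)(N(c1ccc(Cl)cn1)S(=O)(=O)C(F)(F)F)C(F)(F)F
Why: Kinetic deprotonation at C2, the only enolizable position, followed by O-sulfonylation; the low temperature and the poor, pseudo-equatorial silyloxy leaving group should hold back β-elimination.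

Step 19
Reactants: 22 bis(triethylsilyl) ether
Product: 23 3α,14-diol dienyl triflate
Conditions: PPTS, MeOH/CH2Cl2, rt
Reagents that add atoms: none
Why: Mild acid-catalysed methanolysis of both triethylsilyl ethers in one operation, under conditions that the allylsilane and the triflate should survive.

Step 20
Reactants: 23 diol
Product: 24 C14 aldehyde with free 3α-hydroxyl
Conditions: TEMPO (10 mol %), PhI(OAc)2, CH2Cl2, 0 °C → rt
Reagents that add atoms: none
Why: Oxoammonium oxidation, which is selective for the unhindered primary alcohol over the neopentylic C3 carbinol next to the electron-poor enol triflate.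

Step 21
Reactants: 24 triflate aldehyde
Product: 25 (3S,4S,12S,14S)-19-trimethylsilyl-7,16-secotrinervita-1,7,9,15-tetraene-3α,14-diol
Conditions: CrCl2, NiCl2 (cat.), N-[2-(4-isopropyl-4,5-dihydrooxazol-2-yl)-6-methylphenyl]methanesulfonamide (the antipode that gives 25), Et3N, THF, 0.002 M, slow addition, rt
Reagents that add atoms: none
Why: Nozaki–Hiyama–Kishi reaction, in which nickel-catalysed activation of the dienyl triflate, transfer to chromium and addition to the aldehyde tolerate the hydroxyl, the allylsilane and the dienes; high dilution favours the fourteen-membered ring and the chromium-bound chiral ligand is relied on to set 14S.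

Step 22
Reactants: 25 macrocyclic diol
Product: 26 3α,14-diacetate
Conditions: Ac2O, pyridine, DMAP (cat.), CH2Cl2, 0 °C → rt
Reagents that add atoms: acetic anhydride CC(=O)OC(C)=O
Why: Exhaustive DMAP-catalysed acetylation installs both acetates of the target at once and leaves no free hydroxyl for the oxidative step.

Step 23
Reactants: 26 macrocyclic diene allylsilane
Product: 27 2β-chloroacetoxytrinervita-1(15),8(19),9-triene-3α,14-diyl diacetate
Conditions: PdCl2(MeCN)2 (10 mol %), 1,4-benzoquinone (1.0–1.1 equiv), ClCH2CO2H, ClCH2CO2Li, acetone, rt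
Reagents that add atoms: chloroacetic acid O=C(O)CCl
Why: Proposed new method: divalent palladium binds the α face of the ring B diene C16=C15–C1=C2, opposite to the C5–C6 tether, and the allylsilane attacks C16 through C7 in an anti carbopalladation with loss of silicon, which creates the C8=C19 methylene and an η3-allyl complex over C15–C1–C2; benzoquinone-assisted external attack of chloroacetate at C2, again anti to the metal, releases zerovalent palladium, which benzoquinone and acid return to the divalent state. The closest known reaction type is the palladium-catalysed intramolecular 1,4-carbochlorination of cyclohexa-1,3-dienes that carry an allylsilane side chain; new here are the transannular setting, the 2,3-disubstituted diene and a carboxylate as the second nucleophile. Ring A closes in a 5-exo-trig mode (C7 onto C16), which at the same time cuts ring C out of the fourteen-membered ring. C16 is fixed by C4, since the three-atom tether on the β face can only give the cis-fused hydrindene; C7 is fixed by the C8–C14 bridge, which holds C8 over C15 on the concave face; C2 is fixed by the double anti sequence, which places carbon and oxygen cis-1,4 on the β face. The step needs 1,4- over 1,2-addition (secured by the fully substituted C15 terminus of the allyl complex), attack through C7 and not C19 (secured by the β-silicon effect and by a five- against a seven-membered ring), and reaction at the cyclic diene instead of the open-chain dienes (secured by its locked s-cis geometry, by the chloride ligands that enforce external attack, and by limiting benzoquinone to about one equivalent).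

Step 24
Reactants: 27 chloroacetate
Product: 28 CNP0323842.1
Conditions: thiourea, NaHCO3, EtOH/THF, 40 °C
Reagents that add atoms: none
Why: Selective chloroacetate cleavage, in which S-alkylation of thiourea at the CH2Cl group and cyclization onto the ester carbonyl release the C2 hydroxyl near neutrality, so that both acetates stay in place.

## Compound list

1 | (S)-(+)-carvone | CC1=CC[C@@H](CC1=O)C(C)=C | starting material
2 | (5S,6R)-6-methylcarvone | CC1=CC[C@H](C(C)=C)[C@@H](C)C1=O | intermediate
3 | (5R,6R)-6-allyl-6-methylcarvone | CC1=CC[C@H](C(C)=C)[C@@](C)(CC=C)C1=O | intermediate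
4 | C7 aldehyde | CC1=CC[C@H](C(C)=C)[C@@](C)(CCC=O)C1=O | intermediate
5 | 1,1-dibromoalkene enone | CC1=CC[C@H](C(C)=C)[C@@](C)(CCC=C(Br)Br)C1=O | intermediate
6 | 1β,15β-epoxy ketone | C[C@]12O[C@H]1C[C@H](C(C)=C)[C@@](C)(CCC=C(Br)Br)C2=O | intermediate
7 | methoxy hydroperoxide (not isolated) | C[C@]12O[C@H]1C[C@H](C(C)(OC)OO)[C@@](C)(CCC=C(Br)Br)C2=O | intermediate
8 | epoxy ketone 3α-acetate | C[C@]12O[C@H]1C[C@H](OC(C)=O)[C@@](C)(CCC=C(Br)Br)C2=O | intermediate
9 | transposed allylic alcohol 3α-acetate | CC1=C[C@](C)(CCC=C(Br)Br)[C@@H](OC(C)=O)C[C@@H]1O | intermediate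
10 | 1β,3α-diol | CC1=C[C@](C)(CCC=C(Br)Br)[C@@H](O)C[C@@H]1O | intermediate
11 | 3α-hydroxy enone | CC1=C[C@](C)(CCC=C(Br)Br)[C@@H](O)CC1=O | intermediate
12 | 3α-triethylsilyloxy enone (fragment 1) | CC1=C[C@](C)(CCC=C(Br)Br)[C@@H](O[Si](CC)(CC)CC)CC1=O | intermediate
13 | methyl (R)-3-methylglutarate | COC(=O)C[C@H](C)CC(=O)O | starting material
14 | methyl (R)-5-hydroxy-3-methylpentanoate (not isolated) | COC(=O)C[C@H](C)CCO | intermediate
15 | (R)-4-methyloxan-2-one | O=C1C[C@H](C)CCO1 | intermediate
16 | (4R)-4-methyloxan-2-ol | OC1C[C@H](C)CCO1 | intermediate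
17 | (S)-3-methylhex-5-yn-1-ol | C#CC[C@H](C)CCO | intermediate
18 | triethylsilyl ether of 17 | C#CC[C@H](C)CCO[Si](CC)(CC)CC | intermediate
19 | (S,E)-alkenyl pinacol boronate (fragment 2) | CC[Si](CC)(CC)OCC[C@@H](C)C/C=C/B1OC(C)(C)C(C)(C)O1 | intermediate
20 | (7Z,9E)-8-bromo diene | CC1=C[C@](C)(CC/C=C(Br)/C=C/C[C@H](C)CCO[Si](CC)(CC)CC)[C@@H](O[Si](CC)(CC)CC)CC1=O | intermediate
21 | allylsilane diene ketone | CC1=C[C@](C)(CC/C=C(C[Si](C)(C)C)/C=C/C[C@H](C)CCO[Si](CC)(CC)CC)[C@@H](O[Si](CC)(CC)CC)CC1=O | intermediate
22 | dienyl triflate | CC1=C[C@](C)(CC/C=C(C[Si](C)(C)C)/C=C/C[C@H](C)CCO[Si](CC)(CC)CC)[C@@H](O[Si](CC)(CC)CC)C=C1OS(=O)(=O)C(F)(F)F | intermediate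
23 | diol dienyl triflate | CC1=C[C@](C)(CC/C=C(C[Si](C)(C)C)/C=C/C[C@H](C)CCO)[C@@H](O)C=C1OS(=O)(=O)C(F)(F)F | intermediate
24 | triflate aldehyde | CC1=C[C@](C)(CC/C=C(C[Si](C)(C)C)/C=C/C[C@H](C)CC=O)[C@@H](O)C=C1OS(=O)(=O)C(F)(F)F | intermediate
25 | macrocyclic 3α,14S-diol | CC1=C[C@]2(C)CC/C=C(C[Si](C)(C)C)/C=C/C[C@H](C)C[C@H](O)C1=C[C@@H]2O | intermediate
26 | macrocyclic diacetate | CC1=C[C@]2(C)CC/C=C(C[Si](C)(C)C)/C=C/C[C@H](C)C[C@H](OC(C)=O)C1=C[C@@H]2OC(C)=O | intermediate
27 | tricyclic 2β-chloroacetate | C=C1/C=C/C[C@H](C)C[C@H](OC(C)=O)C2=C(C)[C@@H]3[C@H]1CC[C@]3(C)[C@@H](OC(C)=O)[C@@H]2OC(=O)CCl | intermediate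
28 | CNP0323842.1 | C=C1/C=C/C[C@H](C)C[C@H](OC(C)=O)C2=C(C)[C@@H]3[C@H]1CC[C@]3(C)[C@@H](OC(C)=O)[C@@H]2O | target

## Step count and risks

Total step count: 24. Longest linear sequence: 19 steps (steps 1–10 and 16–24).

**Risk 1, step 23.** Divalent palladium may bind only weakly to the hindered α face of the 2,3-disubstituted ring B diene. Protodesilylation, or oxidation of the open-chain diene of 26 or of 27, could then overtake the transannular attack. The fallback is polar and stepwise, uses known reaction types, and sets out from 25.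
- VO(acac)2/t-BuOOH epoxidation, directed by the 3α and the 14S hydroxyl groups to the α face of C1=C2, should give the 1α,2α-epoxy diol F1.
- Ac2O/pyridine gives the epoxy diacetate F2.
- BF3·OEt2 in CH2Cl2 at −78 °C lets the allylsilane open the vinyl epoxide in an anti SN2′ sense. This is an intramolecular Hosomi–Sakurai-type cyclization of an epoxy allylsilane. It closes ring A and gives the 2α-alcohol F3.
- DMP (triacetoxyperiodinane) gives the enone F4.
- Luche reduction (NaBH4, CeCl3·7H2O, MeOH), by axial hydride delivery, should give the equatorial 2β-alcohol. Here the fallback comes back to the route at 28.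

**Risk 2, step 21.** Oligomerization may take the place of ring closure. Facial selectivity at the aldehyde may also be poor, because ligand control has to override the conformational bias of the forming ring. The fallback sets out from 22.
- Selective methanolysis of the primary silyl ether (PPTS, MeOH, 0 °C) gives the mono-silylated alcohol F5.
- DMP gives the aldehyde F6.
- Ligand-free closure with CrCl2/NiCl2 in DMSO gives the C14 carbinol epimers F7.
- DMP gives the cross-conjugated dienone F8.
- Corey–Bakshi–Shibata reduction with the (R)-oxazaborolidine and catecholborane sets the 14S carbinol F9 under reagent control.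
- PPTS/MeOH removes the C3 silyl group. Here the fallback comes back to the route at 25.

**Risk 3, step 7.** Hydrazone formation may be slow at the C16 carbonyl, which is flanked by two fully substituted carbons. The acetate may also be lost by hydrazinolysis. The fallback sets out from 5.
- Ozonolysis in methanol gives the enone methoxy hydroperoxide F10.
- Its Criegee rearrangement (Ac2O, Et3N, DMAP) gives the enone 3α-acetate F11.
- i-Bu2AlH reduces the ketone and cleaves the acetate to the 16,3α-diol F12.
- Ph3SiOReO3-catalysed 1,3-transposition moves the hydroxyl from the neopentylic C16 to C1. It gives 10 together with the 1α-epimeric diol F13.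
- MnO2 oxidizes both. Here the fallback comes back to the route at 11.

## Further compounds

F1 | step 23 | 1α,2α-epoxy diol | CC1=C[C@]2(C)CC/C=C(C[Si](C)(C)C)/C=C/C[C@H](C)C[C@H](O)[C@]13O[C@@H]3[C@@H]2O
F2 | step 23 | epoxy diacetate | CC1=C[C@]2(C)CC/C=C(C[Si](C)(C)C)/C=C/C[C@H](C)C[C@H](OC(C)=O)[C@]13O[C@@H]3[C@@H]2OC(C)=O
F3 | step 23 | 2α-alcohol (2-epimer of 28) | C=C1/C=C/C[C@H](C)C[C@H](OC(C)=O)C2=C(C)[C@@H]3[C@H]1CC[C@]3(C)[C@@H](OC(C)=O)[C@H]2O
F4 | step 23 | C2 enone | C=C1/C=C/C[C@H](C)C[C@H](OC(C)=O)C2=C(C)[C@@H]3[C@H]1CC[C@]3(C)[C@@H](OC(C)=O)C2=O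
F5 | step 21 | mono-silylated alcohol | CC1=C[C@](C)(CC/C=C(C[Si](C)(C)C)/C=C/C[C@H](C)CCO)[C@@H](O[Si](CC)(CC)CC)C=C1OS(=O)(=O)C(F)(F)F
F6 | step 21 | silylated triflate aldehyde | CC1=C[C@](C)(CC/C=C(C[Si](C)(C)C)/C=C/C[C@H](C)CC=O)[C@@H](O[Si](CC)(CC)CC)C=C1OS(=O)(=O)C(F)(F)F
F7 | step 21 | C14 carbinol epimers | CC1=C[C@]2(C)CC/C=C(C[Si](C)(C)C)/C=C/C[C@H](C)CC(O)C1=C[C@@H]2O[Si](CC)(CC)CC
F8 | step 21 | cross-conjugated C14 dienone | CC1=C[C@]2(C)CC/C=C(C[Si](C)(C)C)/C=C/C[C@H](C)CC(=O)C1=C[C@@H]2O[Si](CC)(CC)CC
F9 | step 21 | 14S carbinol, C3 silyl ether | CC1=C[C@]2(C)CC/C=C(C[Si](C)(C)C)/C=C/C[C@H](C)C[C@H](O)C1=C[C@@H]2O[Si](CC)(CC)CC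
F10 | step 7 | enone methoxy hydroperoxide | CC1=CC[C@H](C(C)(OC)OO)[C@@](C)(CCC=C(Br)Br)C1=O
F11 | step 7 | enone 3α-acetate | CC1=CC[C@H](OC(C)=O)[C@@](C)(CCC=C(Br)Br)C1=O
F12 | step 7 | 16,3α-diol (C16 epimers) | CC1=CC[C@H](O)[C@@](C)(CCC=C(Br)Br)C1O
F13 | step 7 | 1α-epimeric diol | CC1=C[C@](C)(CCC=C(Br)Br)[C@@H](O)C[C@H]1O
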